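## Structural features

The target is a flavonol: a benzene ring (ring A) fused through C4a and C8a to a 4-pyranone (ring C), with a 4-methoxyphenyl group (ring B) joined to C2 by a single C–C bond. Ring A is fully substituted. Besides the two fusion carbons it carries oxygen on C5, C6, C7 and C8; only O5 is a free hydroxyl, hydrogen-bonded to the C4 carbonyl, and the other three are methyl ethers. Ring C holds the C4 carbonyl and, next to it, the enolic 3-hydroxyl of a diosphenol. The target has no stereocentre; a saturated precursor of ring C has three contiguous ones (C2, C3, C4), which need no control because all end as trigonal carbons. Sensitive points are the flavonol enol (oxidative cleavage under basic oxidising conditions), the very electron-rich ring A (quinone formation, loss of methyl groups to hard Lewis acids) and, in open-chain precursors, the benzylic O1–C2 ether and any aldehyde next to it. The real difficulty lies in ring A, with five oxygens in a row and exactly one unmasked, and in bringing oxygen to both C3 and C4. The plan uses two features: C3 and C4 of ring C are neighbouring oxygen-bearing carbons, so they can come from a vicinal diol made by joining a formyl group on C4a with a formyl group hung from O1 through C2; and O5 is the only ring A oxygen peri to the C4 carbonyl, so it can be singled out at the very end.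

## Logic of the disconnections

18 to 17: the free O5–H is traced back to an O5–CH3 ether. With all four ring A oxygens as identical methyl ethers, ring A can be built without differentiating them. The forward step must remove one methyl group out of five, guided only by the peri carbonyl, while the 3-hydroxyl is free.

17 to 15 (through 16): no skeletal bond is cut. C3 and C4 are taken down to two carbinols and C2 becomes tetrahedral. This exposes the 1,2-diol pattern that a reductive carbonyl coupling can make. The forward step must oxidise both carbinols without breaking C3–C4, and 16 must tautomerise through its C2–H. Since all three stereocentres of 15 vanish, any diastereomer mixture serves.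

15 to 14: the C3–C4 bond is cut. Both carbons carry hydroxyl groups, so the bond is the product of a pinacol coupling. Ring C is opened, three stereocentres shrink to one racemic centre, and the precursor is an acyclic dialdehyde. The forward step must form the ketyl on the ring A formyl group and close the six-membered ring faster than dimerisation or reductive loss of the aryloxy group.

14 to 13 to 12: no skeletal bond is cut. The two formyl groups are traced to two primary alcohols in 13, and these to the formyl and methyl ester groups of 12. An ester is the robust carrier of the future C3, but it cannot be half-reduced beside an aryl aldehyde, so both carbonyls are reduced and both alcohols re-oxidised. The forward oxidation must be free of amine base, and 14 must be used without storage.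

12 to 9 and 11: the O1–C2 ether bond is cut. This splits the molecule into a ring A half and a ring B half of similar size, with natural polarity (phenoxide plus benzylic α-halo ester). The forward step must O-alkylate a hindered, chelated phenol without base-induced aldol closure of the product.

11 to 10: the C–Br bond is replaced by C–H. The position is benzylic and α to the ester, so radical bromination should find it. The demand is side-chain rather than ring bromination.

9 to 7: the C4a–C4 bond (ring to formyl carbon) is cut. Only one ring position is free and it is ortho to the hydroxyl, so regiochemistry is automatic. The forward formylation must tolerate an electron-rich phenol.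

7 to 4: the C8a–O1 bond is replaced by C–H. 4 is symmetric, its two ring hydrogens are equivalent and each is ortho to a methoxy group, so directed metalation followed by borylation and oxidation installs the oxygen in one step. This is shorter than a formylation followed by a peroxide rearrangement. The demand is monolithiation and an oxidation that spares the new phenol.

4 to 3 to 1: one O–CH3 bond is cut, and the aryl C–O bond of 3 is traced to the aryl C–CHO bond of 1 (through 2). 1 is a cheap aldehyde whose formyl carbon marks the place of the fourth oxygen. The forward rearrangement needs aryl rather than hydride migration, which the ortho and para methoxy groups secure.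

## Other disconnections considered

Alternative 1: The cut goes through ring A instead of ring C: C8–C8a is opened and, one stage further back, C4a–C5.
- **Forward key step.** C5 to C8 with their oxygens come from dimethyl squarate A3, and rings C and B come from a finished pyranone such as 3-(benzyloxy)-5-iodo-2-(4-methoxyphenyl)-4H-pyran-4-one A4. Metalated A4 would add to one carbonyl of A3 to give the carbinol A2, 4-[5-(benzyloxy)-6-(4-methoxyphenyl)-4-oxo-4H-pyran-3-yl]-4-hydroxy-2,3-dimethoxycyclobut-2-en-1-one. On heating, A2 should open to a dienylketene (Moore rearrangement), close by 6π electrocyclisation onto the pyranone C–H carbon and tautomerise to the hydroquinone A1, 3-(benzyloxy)-5,8-dihydroxy-6,7-dimethoxy-2-(4-methoxyphenyl)-4H-chromen-4-one.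
- **In favour.** A1 would carry O6 and O7 methylated and O5 and O8 free. The 5-hydroxyl is chelated, so methylation of O8 alone and hydrogenolysis of the benzyl ether would lead to 18 without any demethylation. The C3 oxygen is present throughout, no stereocentre appears, and there is no reduce-then-reoxidise detour. On differentiation of O5 and on redox economy this plan is the better one.
- **Against.** A4 is a multistep target in its own right. Metalation next to a cross-conjugated pyranone carbonyl invites conjugate addition and ring opening. The electrocyclisation must engage an electron-poor pyranone double bond, a partner with much thinner precedent than benzene or furan rings. A1 is an electron-rich hydroquinone that is easily oxidised to the 5,8-quinone.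
- **Comparison.** The alternative is pericyclic and thermal and builds the crowded ring last; the chosen plan is a single-electron reduction and builds ring A first from a cheap aromatic. Once A4 is counted, the step count is expected to be similar or higher, and the two least precedented steps sit at the convergence point.

Alternative 2: Three bonds of ring C are cut at once: C4a–C4, C4–C3 and O1–C2.
- **Forward key step.** The pieces are 2-iodo-3,4,5,6-tetramethoxyphenol A6 (one iodination from 7), carbon monoxide A8 as the C4 carbon, and 4-ethynylanisole A7. Zerovalent palladium would insert into the C–I bond, take up A8 and couple the acylpalladium with A7 (carbonylative Sonogashira coupling). The ortho-hydroxyaryl ynone would then close by 6-endo-dig oxa-Michael addition to the flavone A5, 5,6,7,8-tetramethoxy-2-(4-methoxyphenyl)-4H-chromen-4-one.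
- **In favour.** Three components join in one flask, with no stereocentre and no side-chain redox work. From 7 the skeleton would be reached in two steps and 17 in three (after C3 hydroxylation), against six in the chosen plan. On convergence and step economy the alternative is clearly better, and in the final demethylation it is equal.
- **Against.** A5 lacks the C3 oxygen. It must be added later to an electron-rich 5-methoxyflavone, by C3 deprotonation and borate oxidation or by epoxidation of the C2–C3 bond. Oxidative addition into a hexasubstituted, very electron-rich aryl iodide flanked by OH and OMe is slow and may be overtaken by alkyne homocoupling or non-carbonylative coupling. The ynone may also close 5-exo-dig to an aurone, and a toxic gas is needed.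
- **Comparison.** The chosen plan builds both the C3 and the C4 oxygen into the ring-forming step, so it needs no late C–H oxidation. It also avoids the flavone-versus-aurone question, because its closure forms C3–C4 rather than O1–C2.

Alternative 3: O1–C2 and C3–C4 are cut, which returns 9 and (E)-1-methoxy-4-(2-nitroethenyl)benzene A10.
- **Forward key step.** The C3–C4 cut is the same as in the chosen plan but with reversed polarity: C3 is the nucleophile (a nitronate) and C4 the electrophile. An amine base would trigger oxa-Michael addition of the phenoxide of 9 to A10, Henry addition onto the formyl group and dehydration, giving racemic 5,6,7,8-tetramethoxy-2-(4-methoxyphenyl)-3-nitro-2H-chromene A9.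
- **In favour.** It starts from the same 9 and forms both ring C bonds in one polar step, with no low-valent metal and no sensitive 14. From 9, 17 could be reached in two or three steps (cascade, nucleophilic epoxidation of the nitroalkene, loss of nitrite with tautomerisation), against five in the chosen plan. On step count and operational simplicity the alternative is the better plan. On the final demethylation and on the erased C2 stereocentre the two are equal.
- **Against.** The formyl group of 9 is flanked on both sides and deactivated by five donor oxygens, so the Henry step may be slow and reversible. A10 is a deactivated Michael acceptor. The exchange of nitrogen for oxygen at C3 is the least general step, and alkaline peroxide can also degrade the flavonol as it forms.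
- **Comparison.** In the chosen plan C3 carries its oxygen from the moment the ring closes, so no heteroatom exchange is needed.

Key step: step 9

Remark on the chemistry: 15 is drawn as the expected 2,3-trans-3,4-cis racemate; any accompanying diastereomers are carried forward together, since C2, C3 and C4 all become trigonal in step 10.

## Route

Step 1
Reactants: 1 2,3,4-trimethoxybenzaldehyde
Product: 3 2,3,4-trimethoxyphenol, via aryl formate 2 (not isolated)
Conditions: 30% aq H2O2, H2SO4 (cat.), MeOH, rt
Reagents that add atoms: hydrogen peroxide, OO
Why: Acid-catalysed Dakin oxidation (a Baeyer–Villiger-type rearrangement): the ortho and para methoxy groups make the aryl group migrate in the peroxy hemiacetal, and formate 2 is transesterified by methanol in the same flask.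

Step 2
Reactants: 3 2,3,4-trimethoxyphenol
Product: 4 1,2,3,4-tetramethoxybenzene
Conditions: MeI, K2CO3, DMF, rt
Reagents that add atoms: iodomethane, CI
Why: Williamson O-methylation of the phenoxide; the symmetric product has only one kind of ring hydrogen, which removes any regiochemical question from step 3.

Step 3
Reactants: 4 1,2,3,4-tetramethoxybenzene
Product: 7 2,3,4,5-tetramethoxyphenol, via aryllithium 5 (not isolated), via dimethyl arylboronate 6 (not isolated)
Conditions: n-BuLi, TMEDA, THF, 0 °C to rt; B(OMe)3, −78 °C to rt; AcOH, 30% aq H2O2, 0 °C to rt
Reagents that add atoms: hydrogen peroxide, OO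
Why: Directed ortho-metalation next to the terminal methoxy group gives 5, which is trapped as 6; peroxide then induces the 1,2-shift of the aryl group from boron to oxygen (borylation–oxidation), and the weakly acidic medium limits oxidation of the electron-rich phenol.

Step 4
Reactants: 7 2,3,4,5-tetramethoxyphenol
Product: 9 2-hydroxy-3,4,5,6-tetramethoxybenzaldehyde, via salicyl alcohol 8 (not isolated)
Conditions: MgCl2, Et3N, (CH2O)n, MeCN, reflux; then 1 M aq HCl
Reagents that add atoms: paraformaldehyde (as formaldehyde), C=O
Why: Magnesium-mediated ortho-formylation (Casnati–Skattebøl): the magnesium phenoxide delivers formaldehyde to the only free position, ortho to oxygen, and 8 is oxidised in situ by hydride transfer to a second formaldehyde.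

Step 5
Reactants: 10 methyl 2-(4-methoxyphenyl)acetate
Product: 11 methyl 2-bromo-2-(4-methoxyphenyl)acetate (racemic)
Conditions: NBS, AIBN (cat.), PhCF3, 80 °C; used crude
Reagents that add atoms: N-bromosuccinimide, O=C1CCC(=O)N1Br
Why: Wohl–Ziegler radical bromination at the C–H that is both benzylic and α to the ester; a non-polar medium and a radical initiator keep NBS from brominating the anisole ring.

Step 6
Reactants: 9 2-hydroxy-3,4,5,6-tetramethoxybenzaldehyde; 11 methyl 2-bromo-2-(4-methoxyphenyl)acetate (racemic)
Product: 12 methyl 2-(2-formyl-3,4,5,6-tetramethoxyphenoxy)-2-(4-methoxyphenyl)acetate (racemic)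
Conditions: K2CO3, DMF, 0 °C to rt
Reagents that add atoms: none
Why: Williamson etherification: SN2 attack of the phenoxide on the activated secondary benzylic α-bromo ester forms O1–C2; carbonate at or below room temperature should be too weak to drive aldol closure of the acidic α-H onto the neighbouring formyl group, and the new centre (future C2) is racemic and later erased.

Step 7
Reactants: 12 methyl 2-(2-formyl-3,4,5,6-tetramethoxyphenoxy)-2-(4-methoxyphenyl)acetate (racemic)
Product: 13 2-[2-(hydroxymethyl)-3,4,5,6-tetramethoxyphenoxy]-2-(4-methoxyphenyl)ethan-1-ol (racemic)
Conditions: LiAlH4, THF, 0 °C; H2O/15% aq NaOH work-up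
Reagents that add atoms: none
Why: Hydride reduction of both the formyl and the ester group; reducing both avoids an impossible chemoselective half-reduction of the ester beside an aryl aldehyde.

Step 8
Reactants: 13 2-[2-(hydroxymethyl)-3,4,5,6-tetramethoxyphenoxy]-2-(4-methoxyphenyl)ethan-1-ol (racemic)
Product: 14 2,3,4,5-tetramethoxy-6-[1-(4-methoxyphenyl)-2-oxoethoxy]benzaldehyde (racemic)
Conditions: DMP, NaHCO3, CH2Cl2, 0 °C to rt; aq Na2S2O3/NaHCO3 work-up; used crude at once
Reagents that add atoms: none
Why: Dess–Martin oxidation of both primary alcohols under buffered, amine-free conditions, chosen to protect the enolisable α-aryl-α-aryloxy aldehyde from aldol closure; the hydroxyls are not vicinal, so no glycol cleavage is possible.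

Step 9
Reactants: 14 2,3,4,5-tetramethoxy-6-[1-(4-methoxyphenyl)-2-oxoethoxy]benzaldehyde (racemic)
Product: 15 rac-(2R,3S,4S)-5,6,7,8-tetramethoxy-2-(4-methoxyphenyl)chromane-3,4-diol (2,3-trans-3,4-cis)
Conditions: SmI2 (0.1 M in THF, 3 equiv), t-BuOH (3 equiv), THF, −78 °C to rt, slow addition of 14 at high dilution; then aq NH4Cl
Reagents that add atoms: none
Why: SmI2 (divalent samarium) should transfer one electron to the ring A formyl group, the more easily reduced carbonyl because it is conjugated, to give a samarium ketyl at the future C4. The ketyl adds to the samarium-activated aliphatic formyl carbon (future C3) in a 6-exo-trig closure of ring C, and a second electron plus protonation by t-BuOH gives the diolate; the closest known reaction type is the SmI2-mediated intramolecular pinacol coupling of dialdehydes to cyclic cis-diols. One trivalent samarium bridging both oxygens in the cyclisation transition state sets the C3 and C4 hydroxyls cis. The existing C2 centre controls C3: the 4-methoxyphenyl group sits pseudo-equatorial in the half-chair and the C3–O bond forms anti to it, which gives the 2,3-trans relationship. The step needs ketyl formation at the aryl aldehyde, intramolecular rather than intermolecular coupling, and C–C bond formation faster than reductive loss of the aryloxy tether. Conjugation with ring A secures the first, the ortho tether together with slow addition at high dilution secures the second, and the third rests on the absence of a leaving group α to the ketyl carbon and on the low temperature, which slows β-scission at the other carbonyl. Diastereomeric purity is not required, because all three centres are removed in step 10.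

Step 10
Reactants: 15 rac-(2R,3S,4S)-5,6,7,8-tetramethoxy-2-(4-methoxyphenyl)chromane-3,4-diol (2,3-trans-3,4-cis)
Product: 17 3-hydroxy-5,6,7,8-tetramethoxy-2-(4-methoxyphenyl)-4H-chromen-4-one, via chromane-3,4-dione 16 (not isolated)
Conditions: IBX (3 equiv), DMSO, rt to 40 °C
Reagents that add atoms: none
Why: IBX oxidises vicinal diols to 1,2-dicarbonyl compounds without cleaving the C–C bond; dione 16 should tautomerise at once through its acidic C2–H to the aromatic 3-hydroxy-4-pyranone, which erases the stereochemistry at C2, C3 and C4.

Step 11
Reactants: 17 3-hydroxy-5,6,7,8-tetramethoxy-2-(4-methoxyphenyl)-4H-chromen-4-one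
Product: 18 3,5-dihydroxy-6,7,8-trimethoxy-2-(4-methoxyphenyl)-4H-chromen-4-one
Conditions: BCl3 (1 M in CH2Cl2, 3 equiv), CH2Cl2, −78 to 0 °C; then MeOH, 1 M aq HCl
Reagents that add atoms: none
Why: Chelation-controlled Lewis-acid ether cleavage: boron held at the C4 carbonyl oxygen reaches only the peri 5-methoxy group through a six-membered chelate and chloride removes that methyl group, while the other four methoxy groups lack such assistance at low temperature; the excess of BCl3 covers the 3-hydroxyl.

## Compound list

1 | 2,3,4-trimethoxybenzaldehyde | COc1ccc(C=O)c(OC)c1OC | starting material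
2 | 2,3,4-trimethoxyphenyl formate | COc1ccc(OC=O)c(OC)c1OC | intermediate
3 | 2,3,4-trimethoxyphenol | COc1ccc(O)c(OC)c1OC | intermediate
4 | 1,2,3,4-tetramethoxybenzene | COc1ccc(OC)c(OC)c1OC | intermediate
5 | (2,3,4,5-tetramethoxyphenyl)lithium | [Li]c1cc(OC)c(OC)c(OC)c1OC | intermediate
6 | dimethyl (2,3,4,5-tetramethoxyphenyl)boronate | COB(OC)c1cc(OC)c(OC)c(OC)c1OC | intermediate
7 | 2,3,4,5-tetramethoxyphenol | COc1cc(O)c(OC)c(OC)c1OC | intermediate
8 | 2-(hydroxymethyl)-3,4,5,6-tetramethoxyphenol | COc1c(O)c(CO)c(OC)c(OC)c1OC | intermediate
9 | 2-hydroxy-3,4,5,6-tetramethoxybenzaldehyde | COc1c(O)c(C=O)c(OC)c(OC)c1OC | intermediate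
10 | methyl 2-(4-methoxyphenyl)acetate | COC(=O)Cc1ccc(OC)cc1 | starting material
11 | methyl 2-bromo-2-(4-methoxyphenyl)acetate (racemic) | COC(=O)C(Br)c1ccc(OC)cc1 | intermediate
12 | methyl 2-(2-formyl-3,4,5,6-tetramethoxyphenoxy)-2-(4-methoxyphenyl)acetate (racemic) | COC(=O)C(Oc1c(C=O)c(OC)c(OC)c(OC)c1OC)c1ccc(OC)cc1 | intermediate
13 | 2-[2-(hydroxymethyl)-3,4,5,6-tetramethoxyphenoxy]-2-(4-methoxyphenyl)ethan-1-ol (racemic) | OCC(Oc1c(CO)c(OC)c(OC)c(OC)c1OC)c1ccc(OC)cc1 | intermediate
14 | 2,3,4,5-tetramethoxy-6-[1-(4-methoxyphenyl)-2-oxoethoxy]benzaldehyde (racemic) | O=Cc1c(OC)c(OC)c(OC)c(OC)c1OC(C=O)c1ccc(OC)cc1 | intermediate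
15 | rac-(2R,3S,4S)-5,6,7,8-tetramethoxy-2-(4-methoxyphenyl)chromane-3,4-diol (2,3-trans-3,4-cis) | COc1ccc(cc1)[C@@H]1[C@@H](O)[C@@H](O)c2c(OC)c(OC)c(OC)c(OC)c2O1 | intermediate
16 | 5,6,7,8-tetramethoxy-2-(4-methoxyphenyl)chromane-3,4-dione (racemic) | COc1ccc(cc1)C1Oc2c(OC)c(OC)c(OC)c(OC)c2C(=O)C1=O | intermediate
17 | 3-hydroxy-5,6,7,8-tetramethoxy-2-(4-methoxyphenyl)-4H-chromen-4-one | COc1ccc(-c2oc3c(OC)c(OC)c(OC)c(OC)c3c(=O)c2O)cc1 | intermediate
18 | 3,5-dihydroxy-6,7,8-trimethoxy-2-(4-methoxyphenyl)-4H-chromen-4-one | COc1ccc(-c2oc3c(OC)c(OC)c(OC)c(O)c3c(=O)c2O)cc1 | target

## Step count and least certain steps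

Total step count: 11. Longest linear sequence: 10 steps (1 to 18 through steps 1–4 and 6–11); the one-step branch (step 5) joins at step 6.

Step 9 (key step). The most likely failure is reductive loss of the tether. Electron transfer to the aliphatic carbonyl followed by β-scission of the C2–O1 bond, or mesolytic cleavage of that doubly activated benzylic ether from the aryl ketyl, would expel a good aryloxide leaving group and a stabilised C2 radical. Intermolecular pinacol dimerisation and plain reduction of both formyl groups are secondary risks. Fallback: set out from 9 and build C3–C4 without any ketyl. An amine-catalysed Petasis-type condensation of 9 with (E)-[2-(4-methoxyphenyl)ethenyl]boronic acid (Bn2NH cat., dioxane/H2O, 90 °C) should transfer the alkenyl group to the iminium carbon, lose the amine and close by oxa-6π electrocyclisation to 5,6,7,8-tetramethoxy-2-(4-methoxyphenyl)-2H-chromene F1. Dihydroxylation of F1 (OsO4 cat., NMO, acetone/H2O) from the face away from the C2 aryl group comes back to the route at 15.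

Step 8. The new aldehyde has an α-hydrogen flanked by an aryl group, an aryloxy group and the carbonyl. Enolisation followed by aldol closure onto the neighbouring formyl group, or air oxidation and hydration during handling, would consume 14. Fallback: set out from 12 and never pass through the diol. Acetalisation of the aryl aldehyde (HC(OMe)3, TsOH cat., MeOH) gives methyl 2-[2-(dimethoxymethyl)-3,4,5,6-tetramethoxyphenoxy]-2-(4-methoxyphenyl)acetate F2. Half-reduction of the α-aryloxy ester (i-Bu2AlH, toluene, −78 °C) gives 2-[2-(dimethoxymethyl)-3,4,5,6-tetramethoxyphenoxy]-2-(4-methoxyphenyl)acetaldehyde F3. Mild acetal hydrolysis (PPTS, wet acetone) then comes back at 14 just before use.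

Step 6. The 4-methoxybenzylic bromide may ionise (solvolysis, hydrolysis by adventitious water), and carbonate may induce aldol cyclisation of 12 onto its own formyl group. Fallback: set out from 10 and form O1–C2 by carbenoid insertion under neutral conditions. Diazo transfer (4-acetamidobenzenesulfonyl azide, DBU, MeCN) gives methyl 2-diazo-2-(4-methoxyphenyl)acetate F4. Slow addition of F4 to 9 with Rh2(OAc)4 (cat., CH2Cl2, rt) should give O–H insertion and come back at 12.

Step 10. Oxidative cleavage of the C3–C4 bond, stalling at the α-hydroxy ketone stage, or further oxidation of the flavonol enol could lower the return. Fallback: set out from 15 and split the oxidation into two different reactions. Benzylic oxidation of the C4 carbinol with activated MnO2 (CH2Cl2, rt) gives rac-(2R,3R)-3-hydroxy-5,6,7,8-tetramethoxy-2-(4-methoxyphenyl)chroman-4-one F5. Dehydrogenation across C2–C3 (I2, KOAc, AcOH, reflux) comes back at 17.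

Step 11. Boron may be tied up in the five-membered 3-O/C4=O chelate so that cleavage stays incomplete, and on warming with excess reagent a second methyl group (a flanked 6- or 7-methoxy) may be lost. Fallback: set out from 17 and change the chelation pattern with a temporary protecting group. Acetylation (Ac2O, pyridine) gives 5,6,7,8-tetramethoxy-2-(4-methoxyphenyl)-4-oxo-4H-chromen-3-yl acetate F6. BCl3 (1.5 equiv, CH2Cl2, −78 to 0 °C), now chelated only between the C4 carbonyl and O5, gives 5-hydroxy-6,7,8-trimethoxy-2-(4-methoxyphenyl)-4-oxo-4H-chromen-3-yl acetate F7. Methanolysis (K2CO3, MeOH, rt) comes back at 18.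

## Further compounds

F1 | step 9 | 5,6,7,8-tetramethoxy-2-(4-methoxyphenyl)-2H-chromene (racemic) | COc1ccc(cc1)C1C=Cc2c(OC)c(OC)c(OC)c(OC)c2O1
F2 | step 8 | methyl 2-[2-(dimethoxymethyl)-3,4,5,6-tetramethoxyphenoxy]-2-(4-methoxyphenyl)acetate (racemic) | COC(=O)C(Oc1c(C(OC)OC)c(OC)c(OC)c(OC)c1OC)c1ccc(OC)cc1
F3 | step 8 | 2-[2-(dimethoxymethyl)-3,4,5,6-tetramethoxyphenoxy]-2-(4-methoxyphenyl)acetaldehyde (racemic) | O=CC(Oc1c(C(OC)OC)c(OC)c(OC)c(OC)c1OC)c1ccc(OC)cc1
F4 | step 6 | methyl 2-diazo-2-(4-methoxyphenyl)acetate | COC(=O)C(=[N+]=[N-])c1ccc(OC)cc1
F5 | step 10 | rac-(2R,3R)-3-hydroxy-5,6,7,8-tetramethoxy-2-(4-methoxyphenyl)chroman-4-one | COc1ccc(cc1)[C@@H]1[C@@H](O)C(=O)c2c(OC)c(OC)c(OC)c(OC)c2O1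
F6 | step 11 | 5,6,7,8-tetramethoxy-2-(4-methoxyphenyl)-4-oxo-4H-chromen-3-yl acetate | CC(=O)Oc1c(-c2ccc(OC)cc2)oc2c(OC)c(OC)c(OC)c(OC)c2c1=O
F7 | step 11 | 5-hydroxy-6,7,8-trimethoxy-2-(4-methoxyphenyl)-4-oxo-4H-chromen-3-yl acetate | CC(=O)Oc1c(-c2ccc(OC)cc2)oc2c(OC)c(OC)c(OC)c(O)c2c1=O
A1 | alternative 1 | 3-(benzyloxy)-5,8-dihydroxy-6,7-dimethoxy-2-(4-methoxyphenyl)-4H-chromen-4-one | COc1ccc(-c2oc3c(O)c(OC)c(OC)c(O)c3c(=O)c2OCc2ccccc2)cc1
A2 | alternative 1 | 4-[5-(benzyloxy)-6-(4-methoxyphenyl)-4-oxo-4H-pyran-3-yl]-4-hydroxy-2,3-dimethoxycyclobut-2-en-1-one (racemic) | COC1=C(OC)C(O)(c2coc(-c3ccc(OC)cc3)c(OCc3ccccc3)c2=O)C1=O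
A3 | alternative 1 | dimethyl squarate (3,4-dimethoxycyclobut-3-ene-1,2-dione) | COC1=C(OC)C(=O)C1=O
A4 | alternative 1 | 3-(benzyloxy)-5-iodo-2-(4-methoxyphenyl)-4H-pyran-4-one | COc1ccc(cc1)-c1occ(I)c(=O)c1OCc1ccccc1
A5 | alternative 2 | 5,6,7,8-tetramethoxy-2-(4-methoxyphenyl)-4H-chromen-4-one | COc1ccc(-c2cc(=O)c3c(OC)c(OC)c(OC)c(OC)c3o2)cc1
A6 | alternative 2 | 2-iodo-3,4,5,6-tetramethoxyphenol | COc1c(O)c(I)c(OC)c(OC)c1OC
A7 | alternative 2 | 4-ethynylanisole (1-ethynyl-4-methoxybenzene) | C#Cc1ccc(OC)cc1
A8 | alternative 2 | carbon monoxide | [C-]#[O+]
A9 | alternative 3 | 5,6,7,8-tetramethoxy-2-(4-methoxyphenyl)-3-nitro-2H-chromene (racemic) | COc1ccc(cc1)C1Oc2c(OC)c(OC)c(OC)c(OC)c2C=C1[N+](=O)[O-]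
A10 | alternative 3 | (E)-1-methoxy-4-(2-nitroethenyl)benzene | COc1ccc(/C=C/[N+](=O)[O-])cc1
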